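**Retrosynthetic overview**
- Only ring B (the saturated ring of the tetralin) is built; both benzene rings are bought.
- Ring B is opened at two bonds at once: C2–C3 (lignan C8'–C8) and C1–C8a (C7'–C6). These are the bonds lignan biosynthesis makes, in the same order: one-electron oxidation, 8–8' radical coupling, then capture of a quinone-methide-type benzylic cation by the second arene.
- This leaves two C6–C3 units: a 3-(3-silyloxy-4-methoxyphenyl)propanal and (E)-coniferyl alcohol diacetate. One oxidative organocatalytic cascade joins them and sets C1, C2 and C3.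
- Aldehyde reduction and one-flask removal of two acetates and the aryl silyl ether finish the synthesis.

Assumption: the SMILES is read literally, so ring A carries OH at C6 (para to C8a, the carbon attached to C1) and OMe at C7, i.e. the 6-hydroxy-7-methoxy regioisomer of (+)-isolariciresinol, all-trans (1S,2R,3R); tetralin numbering has C1 as the aryl-bearing carbon and lignan locants C7–C9/C7'–C9' are used for the side chains.

**Step 1**
Reactants: 1 5-bromo-2-methoxyphenol
Product: 2 tert-butyl(5-bromo-2-methoxyphenoxy)dimethylsilane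
Conditions: TBSCl (1.1 equiv), imidazole (2 equiv), DMF, rt
Reagents that add atoms: tert-butyldimethylsilyl chloride (TBSCl), CC(C)(C)[Si](C)(C)Cl
Why: Imidazole-promoted O-silylation masks the oxidizable phenol while keeping its oxygen a strong para-directing donor for the later Friedel–Crafts ring closure; no stereocentre is formed.

**Step 2**
Reactants: 2 tert-butyl(5-bromo-2-methoxyphenoxy)dimethylsilane; 3 prop-2-en-1-ol (allyl alcohol)
Product: 4 3-[3-(tert-butyldimethylsilyloxy)-4-methoxyphenyl]propanal
Conditions: Pd(OAc)2 (3 mol %), Bu4NCl (1 equiv), NaHCO3 (2.5 equiv), DMF, 80 °C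
Reagents that add atoms: none
Why: Heck reaction under Jeffery conditions, in which the arylpalladium adds to the terminal alkene carbon and β-hydride elimination toward the carbinol gives an enol that tautomerizes to the 3-arylpropanal; no stereocentre is formed.

**Step 3**
Reactants: 5 (E)-2-methoxy-4-(prop-1-en-1-yl)phenyl acetate (isoeugenyl acetate); 6 (Z)-but-2-ene-1,4-diyl diacetate
Product: 7 (E)-3-(4-acetoxy-3-methoxyphenyl)prop-2-en-1-yl acetate (coniferyl alcohol diacetate)
Conditions: RuCl2(=CHPh)(PCy3)(H2IMes) (second-generation Grubbs catalyst, 3 mol %), 6 (3 equiv), CH2Cl2, 40 °C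
Reagents that add atoms: none
Why: Olefin cross-metathesis of a β-methylstyrene with a symmetrical allylic diacetate exchanges the methyl terminus for CH2OAc and gives the thermodynamically preferred E alkene; no stereocentre is formed.

**Step 4**
Reactants: 4 3-[3-(tert-butyldimethylsilyloxy)-4-methoxyphenyl]propanal; 7 (E)-3-(4-acetoxy-3-methoxyphenyl)prop-2-en-1-yl acetate
Product: 9 (1S,2R,3R)-1-(4-acetoxy-3-methoxyphenyl)-2-(acetoxymethyl)-6-(tert-butyldimethylsilyloxy)-7-methoxy-1,2,3,4-tetrahydronaphthalene-3-carbaldehyde, via iminium-bound benzylic cation 8 (not isolated)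
Conditions: (2S,5S)-5-benzyl-2-tert-butyl-3-methylimidazolidin-4-one·CF3CO2H (20 mol %), [Fe(phen)3](SbF6)3 (2.5 equiv; phen = 1,10-phenanthroline), Na2HPO4 (2.5 equiv), H2O (2 equiv), 7 (2.5 equiv), DME, −30 °C
Reagents that add atoms: none
Why: Proposed new method: one-electron oxidation of the chiral enamine of 4 gives a 3π-electron radical cation whose Re face is shielded by the catalyst's benzyl group, so it adds through its Si face to C8' of 7 in an open transition state (styrenyl carbon antiperiplanar to the iminium carbon), forming C8–C8' and setting C3 as R and C2 as R; the benzylic radical is oxidized to the C7' cation 8 (an O-acetylated quinone methide), and Friedel–Crafts attack of the ring carbon para to the silyloxy group through a chair with all three substituents equatorial closes ring B and sets C1 as S; the closest known reaction type is the organo-SOMO radical–polar crossover cycloaddition of 3-arylpropanals with terminal styrenes, extended here to a β-substituted styrene.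

**Step 5**
Reactants: 9 (1S,2R,3R)-1-(4-acetoxy-3-methoxyphenyl)-2-(acetoxymethyl)-6-(tert-butyldimethylsilyloxy)-7-methoxy-1,2,3,4-tetrahydronaphthalene-3-carbaldehyde
Product: 11 (1S,2R,3R)-1-(4-hydroxy-3-methoxyphenyl)-2,3-bis(hydroxymethyl)-7-methoxy-1,2,3,4-tetrahydronaphthalen-6-ol, via silylated diacetate primary alcohol 10 (not isolated)
Conditions: NaBH4 (1.5 equiv), MeOH–THF, 0 °C; then NaOMe (4 equiv), MeOH, rt; AcOH quench
Reagents that add atoms: none
Why: Hydride reduction of the aldehyde followed by Zemplén-type methanolysis of both acetates and of the base-labile aryl silyl ether; the aldehyde is reduced before base is added, so C3 is not epimerized and no stereocentre is touched.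

**Compound list**
1 | 5-bromo-2-methoxyphenol | COc1ccc(Br)cc1O | starting material
2 | tert-butyl(5-bromo-2-methoxyphenoxy)dimethylsilane | COc1ccc(Br)cc1O[Si](C)(C)C(C)(C)C | intermediate
3 | prop-2-en-1-ol (allyl alcohol) | OCC=C | starting material
4 | 3-[3-(tert-butyldimethylsilyloxy)-4-methoxyphenyl]propanal | COc1ccc(CCC=O)cc1O[Si](C)(C)C(C)(C)C | intermediate
5 | (E)-2-methoxy-4-(prop-1-en-1-yl)phenyl acetate (isoeugenyl acetate) | COc1cc(/C=C/C)ccc1OC(C)=O | starting material
6 | (Z)-but-2-ene-1,4-diyl diacetate | CC(=O)OC/C=C\COC(C)=O | starting material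
7 | (E)-3-(4-acetoxy-3-methoxyphenyl)prop-2-en-1-yl acetate (coniferyl alcohol diacetate) | COc1cc(/C=C/COC(C)=O)ccc1OC(C)=O | intermediate
8 | iminium-bound benzylic cation: iminium of the (2S,5S)-imidazolidinone with (2R,3R)-3-(acetoxymethyl)-4-(4-acetoxy-3-methoxyphenyl)-2-[3-(tert-butyldimethylsilyloxy)-4-methoxybenzyl]butanal carrying the positive charge at C4 (lignan C7') | CN1[C@@H](C(C)(C)C)[N+](=C[C@H](Cc2ccc(OC)c(O[Si](C)(C)C(C)(C)C)c2)[C@H](COC(C)=O)[CH+]c2ccc(OC(C)=O)c(OC)c2)[C@@H](Cc2ccccc2)C1=O | intermediate (not isolated)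
9 | (1S,2R,3R)-1-(4-acetoxy-3-methoxyphenyl)-2-(acetoxymethyl)-6-(tert-butyldimethylsilyloxy)-7-methoxy-1,2,3,4-tetrahydronaphthalene-3-carbaldehyde (all-trans) | COc1cc([C@H]2c3cc(OC)c(O[Si](C)(C)C(C)(C)C)cc3C[C@@H](C=O)[C@@H]2COC(C)=O)ccc1OC(C)=O | intermediate
10 | [(1S,2R,3R)-1-(4-acetoxy-3-methoxyphenyl)-6-(tert-butyldimethylsilyloxy)-3-(hydroxymethyl)-7-methoxy-1,2,3,4-tetrahydronaphthalen-2-yl]methyl acetate | COc1cc([C@H]2c3cc(OC)c(O[Si](C)(C)C(C)(C)C)cc3C[C@@H](CO)[C@@H]2COC(C)=O)ccc1OC(C)=O | intermediate (not isolated)
11 | (1S,2R,3R)-1-(4-hydroxy-3-methoxyphenyl)-2,3-bis(hydroxymethyl)-7-methoxy-1,2,3,4-tetrahydronaphthalen-6-ol (all-trans) | COc1cc([C@H]2c3cc(OC)c(O)cc3C[C@@H](CO)[C@@H]2CO)ccc1O | target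

**Step count**
Total steps: 5. Longest linear sequence: 4 steps (steps 1, 2, 4, 5); step 3 is the convergent branch.

**Steps most likely to fail**

Step 4 (highest risk). The β-substituted, acetoxy-bearing styrene 7 may add slowly to the enamine radical cation. The 2,3-anti selectivity of the radical addition is not secured by precedent. Oxygen nucleophiles may intercept the C7' cation before the arene does. The fallback sets out from 4 and 7 and comes back to the route at 11. The C8–C8' bond is still made by organo-SOMO activation with the same imidazolidinone, but under carbo-oxidation conditions ((NH4)2Ce(NO3)6, NaHCO3, wet DME, −40 °C). There the C7' cation is deliberately captured by nitrate, giving the open-chain benzylic nitrate aldehyde F1. NaBH4 and then NaOMe in MeOH reduce the aldehyde and remove the acetates and the silyl group. The freed para-phenoxide expels nitrate to a quinone methide, which the C9 alkoxide closes to the tetrahydrofuran lignan F2. At this lariciresinol-type stage, diastereomers from an unselective radical addition can be separated. CF3CO2H in CH2Cl2 at 0 °C then reopens the benzylic ether to the quinone methide, and Friedel–Crafts closure para to the phenol gives 11 directly (the acid rearrangement of a lariciresinol-type lignan to its cyclolignan).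

Step 2. The electron-rich aryl bromide may react sluggishly, the branched 2-arylpropanal may form alongside, and the aryl silyl ether may be lost in hot DMF. The fallback sets out from 2 and comes back at 4. Negishi coupling of 2 with commercial 2-(1,3-dioxolan-2-yl)ethylzinc bromide, BrZnCH2CH2CH(OCH2CH2O) (Pd(OAc)2, SPhos, THF, 50 °C), gives the acetal tert-butyl{5-[2-(1,3-dioxolan-2-yl)ethyl]-2-methoxyphenoxy}dimethylsilane F3. Aqueous AcOH (80 %, 40 °C) then unmasks aldehyde 4 without touching the aryl silyl ether.

Step 3. Self-metathesis of 5 to the stilbene and incomplete conversion of the internal alkene may lower the yield. The fallback sets out from 5 and comes back at 7. Allylic oxidation of the propenyl methyl group with SeO2 (dioxane–H2O, reflux) gives (E)-4-acetoxy-3-methoxycinnamaldehyde F4. Luche reduction (NaBH4, CeCl3·7H2O, MeOH, −20 °C) gives (E)-4-acetoxy-3-methoxycinnamyl alcohol F5. Ac2O in pyridine then gives 7.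

**Further compounds**
F1 | step 4 | (2R,3R)-3-(acetoxymethyl)-4-(4-acetoxy-3-methoxyphenyl)-2-[3-(tert-butyldimethylsilyloxy)-4-methoxybenzyl]-4-(nitrooxy)butanal (both C4 epimers) | O=C[C@H](Cc1ccc(OC)c(O[Si](C)(C)C(C)(C)C)c1)[C@H](COC(C)=O)C(O[N+](=O)[O-])c1ccc(OC(C)=O)c(OC)c1
F2 | step 4 | [(3R,4R)-2-(4-hydroxy-3-methoxyphenyl)-4-(3-hydroxy-4-methoxybenzyl)oxolan-3-yl]methanol (both C2 epimers) | COc1ccc(C[C@H]2COC(c3ccc(O)c(OC)c3)[C@H]2CO)cc1O
F3 | step 2 | tert-butyl{5-[2-(1,3-dioxolan-2-yl)ethyl]-2-methoxyphenoxy}dimethylsilane | COc1ccc(CCC2OCCO2)cc1O[Si](C)(C)C(C)(C)C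
F4 | step 3 | (E)-4-acetoxy-3-methoxycinnamaldehyde | COc1cc(/C=C/C=O)ccc1OC(C)=O
F5 | step 3 | (E)-4-acetoxy-3-methoxycinnamyl alcohol | COc1cc(/C=C/CO)ccc1OC(C)=O
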